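The data were generated by integration for substances that don't exist; noise was put on by code.

Decide first to treat the south-west flask as the north flask left standing: same charge, longer wait. The question about 270 min then becomes one about where the readings stop falling.

| flask | substrate | catalyst | time |
|---|---|---|---|
| north | 0.600 M | 0.0480 M |  |
| east | 0.240 M | 0.0480 M |  |
| north-west | 0.600 M | 0.0960 M |  |
| south | 0.300 M | 0.0480 M |  |
| south-west | 0.600 M | 0.0480 M | 270 min |

| north run: time / min | north run: [substrate] / M | east run: time / min | east run: [substrate] / M | north-west run: time / min | north-west run: [substrate] / M | south run: time / min | south run: [substrate] / M |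
|---|---|---|---|---|---|---|---|
| 11 | 0.553 | 11 | 0.214 | 11 | 0.519 | 11 | 0.276 |
| 22 | 0.483 | 22 | 0.169 | 22 | 0.394 | 22 | 0.217 |
| 33 | 0.409 | 33 | 0.145 | 33 | 0.311 | 33 | 0.176 |
| 44 | 0.350 | 44 | 0.124 | 44 | 0.285 | 44 | 0.152 |
| 56 | 0.310 | 56 | 0.116 | 56 | 0.274 | 56 | 0.145 |
| 67 | 0.286 | 67 | 0.109 | 67 | 0.272 | 67 | 0.137 |
| 78 | 0.279 | 78 | 0.110 | 78 | 0.281 | 78 | 0.128 |
| 89 | 0.266 | 89 | 0.110 | 89 | 0.270 | 89 | 0.129 |

(each reading ± 0.005 M)

* order of the initial rate in [catalyst], near the charge of the north run, the rate being that where two percent of its substrate are product
* order of the initial rate in [substrate], near the charge of the north run, the rate being that where two percent of its substrate are product (one fixed amount of product, the same in the runs compared)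
* substrate in the south-west run at 270 min, as a share of the substrate charged

- Overall: substrate -> product, with catalyst as catalyst.
- Constant volume, constant temperature.
- Readings of a species count what is bound in complexes too.
- An order is taken over about fifteen percent of the charge, up and down.

Freeze what looks constant, the substrate left when a flask stops falling, counted as a fraction of its charge, and bracket it. From above, the north-west flask has twice the catalyst of north and lies flat over its last 4 readings, which average 45.7 %. From below, the south flask averages 42.8 % over its last two readings, and you take that as the floor.

The north flask tightens the top. Its last reading is 44.3 % of the charge, lower than the one before it, so you expect its continuation to stand there or lower. One reading scatters by 0.833 % of this charge, which brings the ceiling down to 45.2 %. I commit to 44.3 % as the resting share of the north charge, the fraction of it read as substrate, bound forms counted, at the equilibrium position.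

The forecast gives 45.2 %, at the top edge of this bracket, with a range of 43.5 % to 46.5 %. It also gives 0.73 for the catalyst order (0.52 to 0.95) and 0.6 for the substrate order (0.25 to 1). In its words, “Doubling the catalyst leaves the plateau unchanged, so this is a true equilibrium rather than catalyst death”.

The south-west flask stands at 43.6 % of its charge at 270 min, above the floor and below the ceiling, while the orders are 0.57 in catalyst and 0.23 in substrate.

    active catalyst + substrate ⇌ catalyst-substrate complex, settled at all times (3.110 M⁻¹)
    catalyst-substrate complex ⇌ product + active catalyst (0.3924 min⁻¹, 0.8700 M⁻¹ min⁻¹)
    catalyst → active catalyst (0.07860 min⁻¹)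

The slowness of the step from catalyst to active catalyst makes no difference to that share. The resting share leaves 55.7 % of the north charge as product at rest. The east flask has made half of its charge into product at 46.1 min, which, with the same share taken for the east flask, is 89.8 % of its way to rest.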